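## Structural features

The target is an achiral, linear tridepside made of three orsellinate units, rings A, B and C. In each ring C1 carries the carbonyl carbon C7, C2 a hydroxyl, C4 the para oxygen and C6 a methyl group (ring B atoms primed, ring C atoms double-primed). The rings are joined only by two aryl ester bonds, C7'–O4 (ring B onto ring A) and C7''–O4' (ring C onto ring B), and the chain ends in the methyl ester of ring A and the free 4''-OH of ring C. There is no stereocentre, so no stereocentres stand next to each other and every selectivity question is one of chemo- or regiochemistry. The fragile groups are the two depside esters: they have phenoxide leaving groups, are cleaved or scrambled by hydroxide, alkoxide, free phenoxide and warm Lewis acids, and as aryl benzoates can undergo photo-Fries rearrangement. The electron-rich resorcinol ring C is also open to electrophilic substitution. The real difficulty is twofold: every acyl carbon is flanked by two ortho substituents, so each ester must come from a hindered acyl donor, and four hydroxyls (three hydrogen bonded to an ortho carbonyl, one free) must be told apart without basic steps late in the route. The key step exploits the pattern of ring C: C1'' bears the ester carbon C7'' and lies between the oxygenated C2'' and the methylated C6'', and the free hydroxyl on C4'' is meta to O2''. A vinylketene with the ester on its α-carbon (future C1'') and a methyl on the vinyl unit (future C6'') gives exactly this pattern with an alkoxyalkyne (future C2'' and C3''), so the hindered C7''–O4' ester can be installed beforehand as an unhindered β-keto ester.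

## Logic of the disconnections

**19 ⇒ 18.** Only the O2''–H bond is changed, to an O2''–ethyl bond. The cut is made there because the ring-forming step needs an oxygen substituent on its two-carbon partner and leaves it on C2''. The skeleton is not simplified, but 18 is the direct product of a benzannulation. The forward step must cleave one primary alkyl aryl ether beside two depside esters, a methyl ester and three phenols. O2'' is ortho to the C7'' carbonyl, so a chelating boron Lewis acid can single it out.

**18 ⇒ 13 + 14.** Ring C is opened at C1''–C2'', C3''–C4'' and C4''–C5'', and C6'' is returned from C1'' to C4'' (the reverse of a 1,2-shift). The cut is made there because the substitution pattern of ring C is the signature of a vinylketene–alkoxyalkyne union. A whole aromatic ring disappears, and with it the hindered acylation at C7''. C2'' and C3'' come from 14; C1'', C4'', C5'', C6'', the methyl and C7'' come from the acyclic diazo keto ester part of 13. A bond-by-bond check of the cascade reproduces the pattern of 18 without any change of structure. The forward step must generate the ketene without base and without light that the depside chromophores absorb, and must add 14 with the correct polarity. The hydroxyls of 13 are left free on purpose: all are hydrogen bonded, hence poor ketene traps and fast, non-destructive excited-state quenchers. The one hydroxyl that can trap the ketene is the new 4''-OH of 18, and an excess of 14 answers that.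

**13 ⇒ 7 + 10 (through 11 and 12).** The diazo group is removed and the O4'–C7'' bond is cut. At this stage C7'' is the carbonyl of a β-keto ester, which an acylketene forms under neutral conditions with no steric penalty. The gain is the didepside 7 and a six-carbon acyl donor 10. The forward step must acylate O4', the only hydroxyl of 7 that is not hydrogen bonded. Because 12 is a polymerisable vinyl ketone and a base-labile aryl β-keto ester, it is made and diazotised in one flask.

**10 ⇒ 8 + 9.** The bond between the acyl carbon and the doubly activated ring carbon is cut, giving two commercial compounds. The forward step needs C-acylation to win over conjugate addition.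

**7 ⇒ 6 ⇒ 3 + 4 (through 5).** Benzyl groups are put back on O2' and O4', then the O4–C7' bond is cut. This is the one depside bond still made by acylation, and it is formed first, on the simplest partners, where mixed-anhydride activation of a di-ortho-substituted acid is most reliable. The gain is two monocyclic building blocks, one of them commercial. The forward steps need acyl transfer to O4 and not O2 of 4, and an ether cleavage that leaves aryl esters untouched (hydrogenolysis).

**3 ⇒ 2 ⇒ 1.** The three O–benzyl bonds are cut. Both phenols of 1 must be masked before the acid is activated, or it would acylate itself. Exhaustive benzylation followed by hydrolysis of the benzyl ester is the shortest way. The forward demand is hydrolysis of a hindered ester without decarboxylation.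

## Other disconnections considered

**Alternative 1:** The cut falls on both bonds of the ring B acyl carbon, C1'–C7' and C7'–O4. This leads back to the ring C–ring B aryl bromide A1, carbon monoxide A2 and phenol 4.
- **Forward key step:** zerovalent palladium, formed from Pd(OAc)2 and a wide-bite-angle bisphosphine, would insert into the C1'–Br bond of A1. A2 would insert, and the 4-phenoxide of 4 would capture the acylpalladium species to give the tri-O-benzyl tridepside A3. One hydrogenolysis would then give 19.
- **In favour:** the union is convergent and uses 4 unprotected. The hindered ring B ester is made without activating a di-ortho-substituted acid. The end-game is a single neutral debenzylation, which is better than the Lewis-acid dealkylation of the chosen plan.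
- **Against:** the bromide of A1 is electron-rich and flanked by a benzyloxy and a methyl group, so oxidative addition and capture by a weakly nucleophilic phenoxide should both be slow. The base needed to make that phenoxide can transesterify the depside bond already present in A1 and A3. Direct diaryl ether formation and hydrodebromination compete. The bromophenol half of A1 needs its two oxygens differentiated and the bromine placed between oxygen and methyl.
- **Structure:** no ring is built and the resorcinol pattern is not exploited. Each plan still makes one depside bond by classical acylation with 3, so they are equal on that point.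
- **Mechanism:** aryloxycarbonylation is an established thermal reaction with no diazo compound and no light, so on precedent for simple substrates it is equal or better. Its need for base next to a depside is a liability the neutral key step of the chosen plan does not have.
- **Step economy:** an estimated seven operations to 19, equal to or one fewer than the eight of the chosen plan.

**Alternative 2:** Ring B is cut at C1'–C6' and C3'–C4', leading back to the acetoacetate A4 of phenol 4 and phenyl crotonate A5.
- **Forward key step:** the enolate of A4 would add to A5 in a Michael reaction (C1'–C6'). The methyl ketone enolate would then close onto the phenyl ester in a Claisen (Dieckmann-type) condensation (C3'–C4'), giving the racemic dihydro ring B compound A6. Dehydrogenation of A6 would give 7.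
- **In favour:** this is the classical ionic route to orsellinates from cheap components and needs no protecting groups, which is better than the chosen route to 7. The C7'–O4 ester is made as an unhindered acetoacetate, the same advantage the chosen plan has at C7'' (equal).
- **Against:** A4 is an aryl β-keto ester, and its enolate can expel the aryloxy group under the strongly basic conditions. The ring A aryl ester competes with the phenyl ester as acceptor and leaving group, and the free 2-OH consumes base. Aromatisation by halogenation and dehydrohalogenation would also attack the activated ring A.
- **Structure:** it builds ring B, not ring C, and stops at 7, so it competes only with steps 1 to 4 and leaves the ring C problem open.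
- **Mechanism:** it is well understood but is the least compatible of all with a depside bond, whereas the chosen key step runs without base.
- **Step economy:** three operations to 7 against four, better on paper, which would give seven in total when followed by steps 5 to 8.

**Alternative 3:** Ring B is cut at C1'–C2' and C5'–C6', leading back to the but-2-ynoate A7 of phenol 4 and the bis(silyloxy) diene A8.
- **Forward key step:** in a Diels–Alder reaction the nucleophilic CH2 terminus of A8 would bond to the methyl-bearing alkyne carbon (future C6') and the acetal carbon to the ester-bearing one (future C1'). Loss of the methoxy and silyl groups on acidic work-up would aromatise the adduct to the didepside phenol A9, which is identical with 7.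
- **In favour:** the logic is that of the chosen key step, with an orsellinate ring grown on an unhindered ester and its regiochemistry set by the polarity of the partners. It is purely thermal, with no diazo compound and no irradiation of aryl esters, so on operational safety it is better. It needs no protecting groups and reaches 7 in two operations from 4 against four, also better.
- **Against:** a β-methyl ynoate is a sluggish dienophile, and the temperatures it needs are ones at which A8 decomposes or transfers silicon to the free 2-OH. Open-chain Mukaiyama–Michael addition without ring closure is a further risk. As formulated it delivers ring B only.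
- **Structure:** it is the closest relative of the chosen plan and would be a sound replacement for steps 1 to 4. Repeating the same cycloaddition at O4' of 7 would in principle give ring C with no O-alkyl group to remove, one operation fewer than steps 6 to 8.
- **Mechanism:** comparable confidence. The chosen key step has a more reactive pair (ketene and ynol ether at room temperature) but more possible side channels.
- **Step economy:** better for the alternative if its cycloaddition tolerates the three free hydroxyls of 7.

Key step: step 7

Assumption: the target has no stereocentre and is taken as the achiral tridepside methyl ester; every hydroxyl ortho to a carbonyl is assumed to be intramolecularly hydrogen bonded, as in orsellinate esters generally, which underlies the chemoselectivity arguments.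

## Route

Step 1
Reactants: 1 orsellinic acid (2,4-dihydroxy-6-methylbenzoic acid)
Product: 2 benzyl 2,4-bis(benzyloxy)-6-methylbenzoate
Conditions: BnBr (3.5 equiv), K2CO3, DMF, 20 → 60 °C
Reagents that add atoms: benzyl bromide, BrCc1ccccc1
Why: Threefold Williamson-type O-benzylation (SN2); the carboxylate is alkylated first at 20 °C, which removes the risk of decarboxylation, and warming then alkylates the free and finally the hydrogen-bonded phenol.

Step 2
Reactants: 2 benzyl 2,4-bis(benzyloxy)-6-methylbenzoate
Product: 3 2,4-bis(benzyloxy)-6-methylbenzoic acid
Conditions: KOH, DMSO–H2O, 90 °C; then aq. HCl, 0 °C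
Reagents that add atoms: potassium hydroxide, [K+].[OH-]
Why: Ester saponification; the di-ortho-substituted benzoate needs the poorly solvated hydroxide of aqueous DMSO, the benzyl aryl ethers are inert to base, and cold acidification avoids decarboxylation of the electron-rich acid.

Step 3
Reactants: 3 2,4-bis(benzyloxy)-6-methylbenzoic acid; 4 methyl orsellinate (methyl 2,4-dihydroxy-6-methylbenzoate)
Product: 6 methyl 4-{[2,4-bis(benzyloxy)-6-methylbenzoyl]oxy}-2-hydroxy-6-methylbenzoate, via mixed anhydride 5 (not isolated)
Conditions: (CF3CO)2O, toluene, 0 → 20 °C
Reagents that add atoms: none
Why: Depside esterification through the mixed trifluoroacetic anhydride 5, whose di-ortho-substituted acyl group ionises readily to a small acylium-like species that the free 4-OH of 4 captures; the 2-OH is tied up in a hydrogen bond to the ester carbonyl, and no base is present that could cleave the new aryl ester.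

Step 4
Reactants: 6 methyl 4-{[2,4-bis(benzyloxy)-6-methylbenzoyl]oxy}-2-hydroxy-6-methylbenzoate
Product: 7 methyl 4-[(2,4-dihydroxy-6-methylbenzoyl)oxy]-2-hydroxy-6-methylbenzoate (didepside phenol)
Conditions: H2 (1 atm), Pd/C, EtOAc, 20 °C
Reagents that add atoms: none
Why: Catalytic hydrogenolysis of the two benzyl aryl ethers; aryl esters, the methyl ester and the aromatic rings are inert under these neutral conditions, and no alkene is present yet.

Step 5
Reactants: 8 Meldrum's acid (2,2-dimethyl-1,3-dioxane-4,6-dione); 9 methacryloyl chloride
Product: 10 5-(1-hydroxy-2-methylprop-2-en-1-ylidene)-2,2-dimethyl-1,3-dioxane-4,6-dione (methacryloyl Meldrum's acid, enol form)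
Conditions: pyridine (2.2 equiv), CH2Cl2, 0 → 20 °C; aq. HCl wash
Reagents that add atoms: none
Why: C-Acylation of the acidic methylene of Meldrum's acid by the acylpyridinium salt of 9 gives the fully enolised acyl derivative; 9 has no α-hydrogen, so no ketene can form from it, and its α-methyl group slows conjugate addition.

Step 6
Reactants: 7 didepside phenol; 10 methacryloyl Meldrum's acid
Product: 13 3-hydroxy-4-{[3-hydroxy-4-(methoxycarbonyl)-5-methylphenoxy]carbonyl}-5-methylphenyl 2-diazo-4-methyl-3-oxopent-4-enoate, via acylketene 11 (not isolated), via keto ester 12 (not isolated)
Conditions: MeCN, 80 °C; then p-AcNHC6H4SO2N3, Et3N, 0 → 20 °C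
Reagents that add atoms: 4-acetamidobenzenesulfonyl azide, CC(=O)Nc1ccc(cc1)S(=O)(=O)N=[N+]=[N-]
Why: Thermal retro-[4+2] fragmentation of 10 releases acetone, CO2 and acylketene 11, which acylates the only phenol of 7 that is not hydrogen bonded (O4') under neutral conditions to give β-keto ester 12; Regitz diazo transfer to the doubly activated methylene then gives 13 in the same flask, so the polymerisable vinyl keto ester is never stored, and the amine base is kept cold to disfavour expulsion of the aryloxide.

Step 7
Reactants: 13 ring A–ring B aryl 2-diazo-4-methyl-3-oxopent-4-enoate; 14 ethoxyacetylene (ethoxyethyne)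
Product: 18 methyl 4-{[4-({2-ethoxy-4-hydroxy-6-methylbenzoyl}oxy)-2-hydroxy-6-methylbenzoyl]oxy}-2-hydroxy-6-methylbenzoate (2''-O-ethyl tridepside), via vinylketene 15 (not isolated), via cyclobutenone 16 (not isolated), via dienylketene 17 (not isolated)
Conditions: 14 (5 equiv), hν (365 nm), ClCH2CH2Cl, 20 °C; then 80 °C (sealed tube)
Reagents that add atoms: none
Why: Light absorbed by the diazo chromophore of 13 expels N2 and the isopropenyl group shifts from the ketone carbon to the diazo carbon (Wolff rearrangement; a carbon group on the acyl carbon migrates far more readily than an aryloxy group), which creates the C1''–C6'' bond and vinylketene 15 with the aryl ester on its α-carbon. The polarised ynol ether 14 then adds across the ketene C=C bond in a stepwise [2+2] cycloaddition: its unsubstituted, nucleophilic carbon attacks the ketene carbonyl carbon (C3''–C4'') and its oxygen-bearing carbon closes onto the ketene α-carbon (C1''–C2''), giving cyclobutenone 16. On warming, conrotatory 4π-electrocyclic opening of 16 cleaves the bond between the carbonyl carbon and the quaternary carbon to give dienylketene 17, and ring C is closed by thermal disrotatory 6π-electrocyclisation of 17 between the ketene carbon and the isopropenyl CH2 (C4''–C5''), followed by tautomerisation of the cyclohexadienone to the phenol. The closest known reaction type is the Danheiser benzannulation in its photochemical Wolff variant with alkoxy- or siloxyalkynes. No stereocentre is created in 18; the quaternary carbon of 16 is racemic and is destroyed in the ring opening. The required regiochemistry (OEt on C2'', OH on C4'') follows from the matched polarity of the two partners, and the geometry needed for closure (isopropenyl cis to the ketene unit in 17) is reached because ring opening of 16 is reversible while carbocyclic closure is made irreversible by aromatisation. Ketene capture by O–H is held back because the phenols of 13 are hydrogen bonded to ester carbonyls and 14 is in excess, which also shields the new free 4''-OH of 18. Irradiation at 365 nm addresses only the diazo chromophore and lies outside the absorption of the aryl hydroxybenzoate units, so photo-Fries rearrangement of the depside bonds is not expected.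

Step 8
Reactants: 18 2''-O-ethyl tridepside
Product: 19 methyl 4-{[4-({2,4-dihydroxy-6-methylbenzoyl}oxy)-2-hydroxy-6-methylbenzoyl]oxy}-2-hydroxy-6-methylbenzoate (target, CNP0212402.0)
Conditions: BCl3 (5 equiv), CH2Cl2, −78 → 0 °C; then H2O
Reagents that add atoms: none
Why: Chelation-directed Lewis-acid ether cleavage: BCl3 bridges the C7'' carbonyl oxygen and O2'' in a six-membered chelate and chloride removes the ethyl group by SN2 attack, while the other hydroxyls are only borylated and are set free on hydrolysis; there is no other alkyl aryl ether, and the depside and methyl ester groups are expected to survive at or below 0 °C.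

## Compound list

In the names below, "AB-aryl" stands for 3-hydroxy-4-{[3-hydroxy-4-(methoxycarbonyl)-5-methylphenoxy]carbonyl}-5-methylphenyl, bonded through O4' of ring B.

1 | orsellinic acid (2,4-dihydroxy-6-methylbenzoic acid) | Cc1cc(O)cc(O)c1C(=O)O | starting material
2 | benzyl 2,4-bis(benzyloxy)-6-methylbenzoate | Cc1cc(OCc2ccccc2)cc(OCc2ccccc2)c1C(=O)OCc1ccccc1 | intermediate
3 | 2,4-bis(benzyloxy)-6-methylbenzoic acid | Cc1cc(OCc2ccccc2)cc(OCc2ccccc2)c1C(=O)O | intermediate
4 | methyl orsellinate (methyl 2,4-dihydroxy-6-methylbenzoate) | COC(=O)c1c(C)cc(O)cc1O | starting material
5 | 2,4-bis(benzyloxy)-6-methylbenzoic trifluoroacetic anhydride (mixed anhydride; not isolated) | Cc1cc(OCc2ccccc2)cc(OCc2ccccc2)c1C(=O)OC(=O)C(F)(F)F | intermediate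
6 | methyl 4-{[2,4-bis(benzyloxy)-6-methylbenzoyl]oxy}-2-hydroxy-6-methylbenzoate | COC(=O)c1c(C)cc(OC(=O)c2c(C)cc(OCc3ccccc3)cc2OCc2ccccc2)cc1O | intermediate
7 | methyl 4-[(2,4-dihydroxy-6-methylbenzoyl)oxy]-2-hydroxy-6-methylbenzoate (didepside phenol) | COC(=O)c1c(C)cc(OC(=O)c2c(C)cc(O)cc2O)cc1O | intermediate
8 | Meldrum's acid (2,2-dimethyl-1,3-dioxane-4,6-dione) | CC1(C)OC(=O)CC(=O)O1 | starting material
9 | methacryloyl chloride (2-methylprop-2-enoyl chloride) | CC(=C)C(=O)Cl | starting material
10 | 5-(1-hydroxy-2-methylprop-2-en-1-ylidene)-2,2-dimethyl-1,3-dioxane-4,6-dione (methacryloyl Meldrum's acid) | CC(=C)C(O)=C1C(=O)OC(C)(C)OC1=O | intermediate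
11 | 4-methylpenta-1,4-diene-1,3-dione (methacryloylketene; not isolated) | CC(=C)C(=O)C=C=O | intermediate
12 | AB-aryl 4-methyl-3-oxopent-4-enoate (keto ester; not isolated) | C=C(C)C(=O)CC(=O)Oc1cc(C)c(C(=O)Oc2cc(C)c(C(=O)OC)c(O)c2)c(O)c1 | intermediate
13 | AB-aryl 2-diazo-4-methyl-3-oxopent-4-enoate (precursor of the key step) | C=C(C)C(=O)C(=[N+]=[N-])C(=O)Oc1cc(C)c(C(=O)Oc2cc(C)c(C(=O)OC)c(O)c2)c(O)c1 | intermediate
14 | ethoxyacetylene (ethoxyethyne) | C#COCC | starting material
15 | AB-aryl 3-methyl-2-(oxomethylidene)but-3-enoate (vinylketene; not isolated) | C=C(C)C(=C=O)C(=O)Oc1cc(C)c(C(=O)Oc2cc(C)c(C(=O)OC)c(O)c2)c(O)c1 | intermediate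
16 | AB-aryl 2-ethoxy-4-oxo-1-(prop-1-en-2-yl)cyclobut-2-ene-1-carboxylate (racemic cyclobutenone; not isolated) | CCOC1=CC(=O)C1(C(C)=C)C(=O)Oc1cc(C)c(C(=O)Oc2cc(C)c(C(=O)OC)c(O)c2)c(O)c1 | intermediate
17 | AB-aryl (2Z)-3-ethoxy-5-oxo-2-(prop-1-en-2-yl)penta-2,4-dienoate (dienylketene; not isolated) | O=C=C/C(OCC)=C(\C(C)=C)C(=O)Oc1cc(C)c(C(=O)Oc2cc(C)c(C(=O)OC)c(O)c2)c(O)c1 | intermediate
18 | methyl 4-{[4-({2-ethoxy-4-hydroxy-6-methylbenzoyl}oxy)-2-hydroxy-6-methylbenzoyl]oxy}-2-hydroxy-6-methylbenzoate (2''-O-ethyl tridepside, product of the key step) | COC(=O)c1c(C)cc(OC(=O)c2c(C)cc(OC(=O)c3c(C)cc(O)cc3OCC)cc2O)cc1O | intermediate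
19 | methyl 4-{[4-({2,4-dihydroxy-6-methylbenzoyl}oxy)-2-hydroxy-6-methylbenzoyl]oxy}-2-hydroxy-6-methylbenzoate (CNP0212402.0) | COC(=O)c1c(C)cc(OC(=O)c2c(C)cc(OC(=O)c3c(C)cc(O)cc3O)cc2O)cc1O | target

## Step count and least certain steps

Total step count: 8 (steps 1 to 8). Longest linear sequence: 7 steps (1, 2, 3, 4, 6, 7, 8, from orsellinic acid); step 5 is a one-step branch.

**Step 7 (key step).**
- Ester-substituted vinylketenes are the less explored members of this reaction class, and 15 is also an α-oxo ketene. The zwitterion formed with 14, or the wrong geometry of 17, may therefore close through the ester carbonyl oxygen to a pyranone-type ring and not through carbon.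
- The free 4''-OH that builds up with the product may be acylated by 15.
- The excited diazo compound may partition towards carbene-type addition to the alkyne.
- Any light absorbed by the aryl esters could start photo-Fries cleavage of the depside bonds.
- Fallback: ring C is attached ready-made and not grown. The route is left at 7, which is acylated at O4' with acid 3 under the conditions of step 3 (through 5) to give the 2'',4''-di-O-benzyl tridepside F1. Hydrogenolysis over Pd/C as in step 4 returns to the route at 19. Both operations are the reaction types of steps 3 and 4; the price is a second hindered acylation, now with one free and two hydrogen-bonded phenols competing.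

**Step 6.**
- Acylketene 11 may lose its preference for O4' and also acylate a hydrogen-bonded hydroxyl.
- The vinyl keto ester 12 may oligomerise by Michael addition before it is diazotised.
- The amine base may trigger E1cB expulsion of the aryloxide from 12.
- Fallback: the chain is built on the phenol in the opposite order, with the diazo group present from the start. From 7, O-acylation at O4' with N-succinimidyl diazoacetate (Et3N, THF) would give the aryl diazoacetate F2. DBU-catalysed aldol-type addition of F2 to methacrolein would give the racemic β-hydroxy-α-diazo ester F3. Oxidation of the allylic alcohol with Dess–Martin periodinane returns to the route at 13. This avoids the acylketene, compound 12 and the diazo transfer.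

**Step 8.**
- Displacement at an ethyl group is slower than at methyl, so the dealkylation may stall at low temperature.
- Forcing it invites Lewis-acid cleavage or acyl migration of the depside bonds and attack on the hindered methyl ester.
- Fallback: a different oxygen substituent is carried through the benzannulation. From 13, the key step would be run with (triisopropylsilyloxy)ethyne F4 in place of 14. F4 is a silyl ynol ether that would have to be prepared separately by O-silylation of the lithium ynolate with triisopropylsilyl triflate. This should give the 2''-O-triisopropylsilyl tridepside F5. Cleavage of its aryl silyl ether with HF·pyridine in THF returns to the route at 19 without any Lewis acid.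

**Step 5.**
- Conjugate addition of the Meldrum's acid anion or of pyridine to 9, or polymerisation of the acryloyl unit, may compete with C-acylation.
- 10 may decompose on isolation.
- Fallback: acylketene 11 is generated from a tert-butyl β-keto ester and not from 10. Aldol addition of the lithium enolate of tert-butyl acetate to methacrolein (THF, −78 °C) would give racemic tert-butyl 3-hydroxy-4-methylpent-4-enoate F6. Oxidation with Dess–Martin periodinane would give tert-butyl 4-methyl-3-oxopent-4-enoate F7. Heating F7 with 7 in toluene at 110 °C (thermal loss of tert-butanol through 11) rejoins the route at 12, which is diazotised as in step 6. The fallback sets out from 7 and comes back at 12.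

## Further compounds

F1 | step 7 | methyl 4-{[4-({2,4-bis(benzyloxy)-6-methylbenzoyl}oxy)-2-hydroxy-6-methylbenzoyl]oxy}-2-hydroxy-6-methylbenzoate | COC(=O)c1c(C)cc(OC(=O)c2c(C)cc(OC(=O)c3c(C)cc(OCc4ccccc4)cc3OCc3ccccc3)cc2O)cc1O
F2 | step 6 | AB-aryl 2-diazoacetate | [N-]=[N+]=CC(=O)Oc1cc(C)c(C(=O)Oc2cc(C)c(C(=O)OC)c(O)c2)c(O)c1
F3 | step 6 | AB-aryl 2-diazo-3-hydroxy-4-methylpent-4-enoate (racemic) | C=C(C)C(O)C(=[N+]=[N-])C(=O)Oc1cc(C)c(C(=O)Oc2cc(C)c(C(=O)OC)c(O)c2)c(O)c1
F4 | step 8 | (triisopropylsilyloxy)ethyne | C#CO[Si](C(C)C)(C(C)C)C(C)C
F5 | step 8 | methyl 4-{[4-({4-hydroxy-6-methyl-2-[(triisopropylsilyl)oxy]benzoyl}oxy)-2-hydroxy-6-methylbenzoyl]oxy}-2-hydroxy-6-methylbenzoate | COC(=O)c1c(C)cc(OC(=O)c2c(C)cc(OC(=O)c3c(C)cc(O)cc3O[Si](C(C)C)(C(C)C)C(C)C)cc2O)cc1O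
F6 | step 5 | tert-butyl 3-hydroxy-4-methylpent-4-enoate (racemic) | C=C(C)C(O)CC(=O)OC(C)(C)C
F7 | step 5 | tert-butyl 4-methyl-3-oxopent-4-enoate | C=C(C)C(=O)CC(=O)OC(C)(C)C
A1 | alternative 1 | 3-(benzyloxy)-4-bromo-5-methylphenyl 2,4-bis(benzyloxy)-6-methylbenzoate | Cc1cc(OC(=O)c2c(C)cc(OCc3ccccc3)cc2OCc2ccccc2)cc(OCc2ccccc2)c1Br
A2 | alternative 1 | carbon monoxide | [C-]#[O+]
A3 | alternative 1 | methyl 4-{[2-(benzyloxy)-4-({2,4-bis(benzyloxy)-6-methylbenzoyl}oxy)-6-methylbenzoyl]oxy}-2-hydroxy-6-methylbenzoate (tri-O-benzyl tridepside) | COC(=O)c1c(C)cc(OC(=O)c2c(C)cc(OC(=O)c3c(C)cc(OCc4ccccc4)cc3OCc3ccccc3)cc2OCc2ccccc2)cc1O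
A4 | alternative 2 | 3-hydroxy-4-(methoxycarbonyl)-5-methylphenyl 3-oxobutanoate | COC(=O)c1c(C)cc(OC(=O)CC(C)=O)cc1O
A5 | alternative 2 | phenyl (E)-but-2-enoate | C/C=C/C(=O)Oc1ccccc1
A6 | alternative 2 | 3-hydroxy-4-(methoxycarbonyl)-5-methylphenyl 2-hydroxy-6-methyl-4-oxocyclohex-1-ene-1-carboxylate (racemic, enol form) | COC(=O)c1c(C)cc(OC(=O)C2=C(O)CC(=O)CC2C)cc1O
A7 | alternative 3 | 3-hydroxy-4-(methoxycarbonyl)-5-methylphenyl but-2-ynoate | COC(=O)c1c(C)cc(OC(=O)C#CC)cc1O
A8 | alternative 3 | 1-methoxy-1,3-bis(trimethylsilyloxy)buta-1,3-diene (geometry at C1=C2 not defined) | COC(O[Si](C)(C)C)=CC(=C)O[Si](C)(C)C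
A9 | alternative 3 | methyl 4-[(2,4-dihydroxy-6-methylbenzoyl)oxy]-2-hydroxy-6-methylbenzoate (identical with 7) | COC(=O)c1c(C)cc(OC(=O)c2c(C)cc(O)cc2O)cc1O
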